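1. 22 ⇐ 21 ⇐ 20: after the key step only a hydrogenation (ring alkene, benzylidene acetal) and a hydrodecarboxylation remain.
2. Key disconnection: the bond from ring carbon C11 to the first chain carbon (Cα) is formed by Ireland–Claisen rearrangement of ester 17. Chain acid 16 is tethered through its own carboxyl group to the C9 hydroxyl, and that carboxyl group is removed at the end.
3. Enabling feature: in six-membered ring A the chain-bearing C11 is the far end of the allylic unit C9–C10=C11, and C9 is bonded to C8, a carbon shared with cyclobutane ring B. Ring B screens one face of ring A, so hydride places the C9 hydroxyl on the concave face (cis to ring B), and the suprafacial [3,3] shift hands that face on to C11.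
4. 17 ⇐ racemic allylic alcohol 13 + acid 16 (the lipase esterification doubles as the resolution); 13 ⇐ enone 12 ⇐ ketone 11 ⇐ cyclohex-2-enone 9 + bicyclo[2.2.0]hex-2-ene 8; 16 ⇐ glycerol acetal 14 + bromo acid 15.
5. Ring order: ring D is bought in anhydride 1; ring C is closed by Ramberg–Bäcklund ring contraction (step 5); ring B is closed by [2+2] photocycloaddition (step 6), which also joins on ring A from 9.

Key step: step 11

Remarks
- Locants follow tetracyclo[6.4.0.0(2,7).0(3,6)]dodecane and are kept fixed: ring A = C1, C8, C9, C10, C11, C12; ring B = C1, C2, C7, C8; ring C = C2, C3, C6, C7; ring D = C3, C4, C5, C6. "cis,anti,cis,anti,cis" means every ring fusion is cis and neighbouring rings lie on opposite faces; Cα is the chain carbon bonded to C11.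
- Assumption: the glycerol unit is carried as the commercial cis-1,3-O-benzylidene acetal 14; its relative configuration does not matter because the acetal is cleaved in step 12.
- Compounds 10–13 are racemates; their SMILES show the enantiomer that the resolution in step 10 carries on.
- Cα in compounds 19–21 is formed as an epimeric mixture of no consequence (it becomes CH2 in step 13) and is written without configuration.

Step 1
Reactants: 1 cis-cyclobutane-1,2-dicarboxylic anhydride
Product: 2 cis-cyclobutane-1,2-diyldimethanol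
Conditions: LiAlH4, THF, 0 °C to reflux; H2O/aq. NaOH work-up
Reagents that add atoms: none
Why: LiAlH4 reduction of a cyclic anhydride to the 1,4-diol is reliable and leaves the two cis ring stereocentres of the starting material untouched.

Step 2
Reactants: 2 cis-cyclobutane-1,2-diyldimethanol
Product: 3 cis-cyclobutane-1,2-diylbis(methylene) dimethanesulfonate
Conditions: MsCl, Et3N, CH2Cl2, 0 °C
Reagents that add atoms: methanesulfonyl chloride CS(=O)(=O)Cl
Why: Mesylation of the two primary alcohols turns them into leaving groups without touching the ring.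

Step 3
Reactants: 3 cis-cyclobutane-1,2-diylbis(methylene) dimethanesulfonate
Product: 4 cis-3-thiabicyclo[3.2.0]heptane
Conditions: Na2S·9H2O, DMF, 70 °C
Reagents that add atoms: sodium sulfide [Na+].[Na+].[S-2]
Why: Double SN2 alkylation of sulfide closes the thiolane, the cis-fused bicycle being the only ring the cis dimesylate can form.

Step 4
Reactants: 4 cis-3-thiabicyclo[3.2.0]heptane
Product: 6 2-chloro-cis-3-thiabicyclo[3.2.0]heptane 3,3-dioxide, via α-chloro sulfide 5 (not isolated)
Conditions: NCS, CH2Cl2, 0 °C; then mCPBA, CH2Cl2, 0 → 25 °C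
Reagents that add atoms: N-chlorosuccinimide O=C1CCC(=O)N1Cl; 3-chloroperoxybenzoic acid OOC(=O)c1cccc(Cl)c1
Why: NCS α-chlorination of the sulfide (chlorosulfonium ion, then thionium ion) followed by peracid oxidation at sulfur gives the α-chloro sulfone needed for the Ramberg–Bäcklund reaction, and the C–Cl stereocentre, formed unselectively, is destroyed in step 5.

Step 5
Reactants: 6 2-chloro-cis-3-thiabicyclo[3.2.0]heptane 3,3-dioxide
Product: 8 bicyclo[2.2.0]hex-2-ene, via episulfone 7 (not isolated)
Conditions: KOt-Bu, diglyme, 0 → 25 °C; volatile product distilled into a cold trap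
Reagents that add atoms: none
Why: In this Ramberg–Bäcklund reaction, deprotonation at the α'-CH2, 1,3-displacement of chloride to episulfone 7 and cheletropic loss of SO2 contract the thiolane to the cyclobutene of ring C, whose cis fusion to ring D is the only geometry possible.

Step 6
Reactants: 8 bicyclo[2.2.0]hex-2-ene; 9 cyclohex-2-en-1-one
Product: 11 rac-cis,anti,cis,anti,cis-tetracyclo[6.4.0.0(2,7).0(3,6)]dodecan-9-one, via trans-fused photoadduct 10 (not isolated)
Conditions: hν (350–366 nm, Pyrex filter), 8 (3 equiv, excess recovered by distillation), CH2Cl2, −20 °C; then basic Al2O3, CH2Cl2, 25 °C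
Reagents that add atoms: none
Why: In this enone–alkene [2+2] photocycloaddition (triplet enone, 1,4-diradical) the enone bonds to the exo face of 8 (anti to ring D) and ring B closes with ring A anti to ring C, while basic Al2O3 epimerises C8 of any trans-fused adduct 10 to the more stable cis ring fusion, so the racemic cis,anti,cis,anti,cis ketone should result.

Step 7
Reactants: 11 rac-cis,anti,cis,anti,cis-tetracyclo[6.4.0.0(2,7).0(3,6)]dodecan-9-one
Product: 12 rac-cis,anti,cis,anti,cis-tetracyclo[6.4.0.0(2,7).0(3,6)]dodec-10-en-9-one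
Conditions: IBX, 4-methoxypyridine N-oxide, DMSO, 25 °C
Reagents that add atoms: none
Why: IBX dehydrogenation of the ketone runs through the enol toward the C10 methylene, not toward the strained cyclobutane carbon C8, and should give the C10=C11 enone without touching a stereocentre.

Step 8
Reactants: 12 rac-cis,anti,cis,anti,cis-tetracyclo[6.4.0.0(2,7).0(3,6)]dodec-10-en-9-one
Product: 13 rac-cis,anti,cis,anti,cis-tetracyclo[6.4.0.0(2,7).0(3,6)]dodec-10-en-9-ol with the hydroxyl cis to ring B
Conditions: CeCl3·7H2O, NaBH4, MeOH, −78 → 0 °C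
Reagents that add atoms: none
Why: In this Luche 1,2-reduction the hydride attacks C9 from the convex face of ring A, away from ring B and the inward-pointing C7–H, so the hydroxyl ends up cis to ring B (9R in the enantiomer drawn).

Step 9
Reactants: 14 cis-2-phenyl-1,3-dioxan-5-ol; 15 9-bromononanoic acid
Product: 16 9-[(cis-2-phenyl-1,3-dioxan-5-yl)oxy]nonanoic acid
Conditions: NaH (2.5 equiv), THF/DMF, 0 → 50 °C; cold 1 M HCl to pH 4
Reagents that add atoms: none
Why: In this Williamson ether synthesis the sodium alkoxide of 14 displaces the primary bromide of the carboxylate salt of 15 by SN2, the carboxylate being a far weaker nucleophile than the alkoxide.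

Step 10
Reactants: 13 rac-cis,anti,cis,anti,cis-tetracyclo[6.4.0.0(2,7).0(3,6)]dodec-10-en-9-ol; 16 9-[(cis-2-phenyl-1,3-dioxan-5-yl)oxy]nonanoic acid
Product: 17 (9R)-cis,anti,cis,anti,cis-tetracyclo[6.4.0.0(2,7).0(3,6)]dodec-10-en-9-yl 9-[(cis-2-phenyl-1,3-dioxan-5-yl)oxy]nonanoate
Conditions: immobilised lipase (chosen from a panel for the (9R)-ester), 16 (0.45 equiv), 4 Å molecular sieves, toluene, 40 °C; stopped before half of 13 is consumed
Reagents that add atoms: none
Why: In this lipase-catalysed enantioselective esterification (kinetic resolution by the size difference between the bulky C8 branch and the C10 vinyl carbon) the (9R)-alcohol should be acylated by the chosen enzyme with retention at C9, while the (9S)-enantiomer of 13 stays as free alcohol and is removed by chromatography.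

Step 11
Reactants: 17 (9R)-cis,anti,cis,anti,cis-tetracyclo[6.4.0.0(2,7).0(3,6)]dodec-10-en-9-yl 9-[(cis-2-phenyl-1,3-dioxan-5-yl)oxy]nonanoate
Product: 20 2-[cis,anti,cis,anti,cis-tetracyclo[6.4.0.0(2,7).0(3,6)]dodec-9-en-11-yl]-9-[(cis-2-phenyl-1,3-dioxan-5-yl)oxy]nonanoic acid with the C11 substituent cis to ring B, via silyl ketene acetal 18 (not isolated), via trimethylsilyl ester 19 (not isolated)
Conditions: LiN(i-Pr)2, THF, −78 °C; Me3SiCl, −78 → 25 °C, then 60 °C; cold 1 M HCl work-up
Reagents that add atoms: none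
Why: LiN(i-Pr)2 enolises the ester, Me3SiCl traps the enolate on oxygen as silyl ketene acetal 18, and 18 undergoes a concerted suprafacial [3,3]-sigmatropic shift in which the C9–O bond breaks while Cα bonds to C11, giving silyl ester 19, which the work-up hydrolyses to acid 20. The closest known reaction type is the Ireland–Claisen rearrangement of cyclohex-2-enyl alkanoates. No ring is closed; the six-membered (boat or chair) array exists only in the transition state. The new ring stereocentre C11 is controlled by the C9 carbinol centre: because the shift is suprafacial across C9–C10–C11, Cα is delivered to the concave face, cis to ring B, where a reagent from outside would not go, while Cα itself forms as a mixture that step 13 erases. The step needs O- over C-silylation and rearrangement over elimination or ketene loss, and these are secured by the hard silyl chloride at low temperature, by the single acidic C–H site of 17 and by the fixed cisoid allyl unit of ring A, which leaves C11 as the only terminus within reach.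

Step 12
Reactants: 20 2-[cis,anti,cis,anti,cis-tetracyclo[6.4.0.0(2,7).0(3,6)]dodec-9-en-11-yl]-9-[(cis-2-phenyl-1,3-dioxan-5-yl)oxy]nonanoic acid
Product: 21 9-[(1,3-dihydroxypropan-2-yl)oxy]-2-[cis,anti,cis,anti,cis-tetracyclo[6.4.0.0(2,7).0(3,6)]dodecan-11-yl]nonanoic acid
Conditions: H2 (1 atm), Pd(OH)2/C, EtOAc/MeOH, 25 °C
Reagents that add atoms: none
Why: Heterogeneous catalytic hydrogenation saturates the C9=C10 alkene, where no stereocentre arises (and should palladium first move the double bond to C10=C11, hydrogen delivery from the convex face restores the same C11 configuration), and hydrogenolyses the benzylidene acetal to the 1,3-diol.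

Step 13
Reactants: 21 9-[(1,3-dihydroxypropan-2-yl)oxy]-2-[cis,anti,cis,anti,cis-tetracyclo[6.4.0.0(2,7).0(3,6)]dodecan-11-yl]nonanoic acid
Product: 22 2-({8-[(11S)-cis,anti,cis,anti,cis-tetracyclo[6.4.0.0(2,7).0(3,6)]dodecan-11-yl]octyl}oxy)propane-1,3-diol with the chain cis to ring B (CNP0193334.1)
Conditions: 9-mesityl-10-phenylacridinium tetrafluoroborate (5 mol %), (PhS)2 (10 mol %), i-Pr2NEt (20 mol %), CF3CH2OH, 450 nm LEDs, 25 °C
Reagents that add atoms: none
Why: In this photoredox hydrodecarboxylation the excited acridinium oxidises the carboxylate, loss of CO2 gives a secondary alkyl radical that is not adjacent to any cyclobutane carbon (so no ring opening), and thiophenol formed in the flask transfers a hydrogen atom, which turns Cα into CH2 and leaves the seven ring stereocentres untouched.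

Compound list
1 | cis-cyclobutane-1,2-dicarboxylic anhydride | O=C1OC(=O)[C@@H]2CC[C@H]12 | starting material
2 | cis-cyclobutane-1,2-diyldimethanol | OC[C@@H]1CC[C@@H]1CO | intermediate
3 | cis-cyclobutane-1,2-diylbis(methylene) dimethanesulfonate | CS(=O)(=O)OC[C@@H]1CC[C@@H]1COS(C)(=O)=O | intermediate
4 | cis-3-thiabicyclo[3.2.0]heptane | C1SC[C@@H]2CC[C@H]12 | intermediate
5 | 2-chloro-cis-3-thiabicyclo[3.2.0]heptane (α-chloro sulfide, C2 epimers) | ClC1SC[C@@H]2CC[C@H]12 | intermediate
6 | 2-chloro-cis-3-thiabicyclo[3.2.0]heptane 3,3-dioxide (C2 epimers) | ClC1S(=O)(=O)C[C@@H]2CC[C@H]12 | intermediate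
7 | 3-thiatricyclo[3.2.0.0(2,4)]heptane 3,3-dioxide (episulfone) | O=S1(=O)C2C1[C@@H]1CC[C@H]21 | intermediate
8 | bicyclo[2.2.0]hex-2-ene (rings C and D) | C1=C[C@@H]2CC[C@H]12 | intermediate
9 | cyclohex-2-en-1-one | O=C1C=CCCC1 | starting material
10 | rac-C8 epimer of 11 (ring A trans-fused to ring B) | C1CC(=O)[C@H]2[C@H](C1)[C@H]1[C@@H]3CC[C@@H]3[C@@H]21 | intermediate
11 | rac-cis,anti,cis,anti,cis-tetracyclo[6.4.0.0(2,7).0(3,6)]dodecan-9-one | C1CC(=O)[C@@H]2[C@H](C1)[C@H]1[C@@H]3CC[C@@H]3[C@@H]21 | intermediate
12 | rac-cis,anti,cis,anti,cis-tetracyclo[6.4.0.0(2,7).0(3,6)]dodec-10-en-9-one | C1=CC(=O)[C@@H]2[C@H](C1)[C@H]1[C@@H]3CC[C@@H]3[C@@H]21 | intermediate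
13 | rac-cis,anti,cis,anti,cis-tetracyclo[6.4.0.0(2,7).0(3,6)]dodec-10-en-9-ol, hydroxyl cis to ring B (9R shown) | C1=C[C@@H](O)[C@@H]2[C@H](C1)[C@H]1[C@@H]3CC[C@@H]3[C@@H]21 | intermediate
14 | cis-2-phenyl-1,3-dioxan-5-ol (cis-1,3-O-benzylideneglycerol) | O[C@H]1CO[C@@H](c2ccccc2)OC1 | starting material
15 | 9-bromononanoic acid | OC(=O)CCCCCCCCBr | starting material
16 | 9-[(cis-2-phenyl-1,3-dioxan-5-yl)oxy]nonanoic acid | OC(=O)CCCCCCCCO[C@H]1CO[C@@H](c2ccccc2)OC1 | intermediate
17 | (9R)-cis,anti,cis,anti,cis-tetracyclo[6.4.0.0(2,7).0(3,6)]dodec-10-en-9-yl 9-[(cis-2-phenyl-1,3-dioxan-5-yl)oxy]nonanoate | C1=C[C@@H](OC(=O)CCCCCCCCO[C@H]4CO[C@@H](c5ccccc5)OC4)[C@@H]2[C@H](C1)[C@H]1[C@@H]3CC[C@@H]3[C@@H]21 | intermediate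
18 | (E)-O-trimethylsilyl ketene acetal of 17 (geometry expected, immaterial) | C1=C[C@@H](O/C(O[Si](C)(C)C)=C\CCCCCCCO[C@H]4CO[C@@H](c5ccccc5)OC4)[C@@H]2[C@H](C1)[C@H]1[C@@H]3CC[C@@H]3[C@@H]21 | intermediate
19 | trimethylsilyl ester of 20 | C[Si](C)(C)OC(=O)C(CCCCCCCO[C@H]4CO[C@@H](c5ccccc5)OC4)[C@H]1C=C[C@@H]2[C@H](C1)[C@H]1[C@@H]3CC[C@@H]3[C@@H]21 | intermediate
20 | 2-[cis,anti,cis,anti,cis-tetracyclo[6.4.0.0(2,7).0(3,6)]dodec-9-en-11-yl]-9-[(cis-2-phenyl-1,3-dioxan-5-yl)oxy]nonanoic acid, C11 substituent cis to ring B | OC(=O)C(CCCCCCCO[C@H]4CO[C@@H](c5ccccc5)OC4)[C@H]1C=C[C@@H]2[C@H](C1)[C@H]1[C@@H]3CC[C@@H]3[C@@H]21 | intermediate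
21 | 9-[(1,3-dihydroxypropan-2-yl)oxy]-2-[cis,anti,cis,anti,cis-tetracyclo[6.4.0.0(2,7).0(3,6)]dodecan-11-yl]nonanoic acid, C11 substituent cis to ring B | OC(=O)C(CCCCCCCOC(CO)CO)[C@H]1CC[C@@H]2[C@H](C1)[C@H]1[C@@H]3CC[C@@H]3[C@@H]21 | intermediate
22 | 2-({8-[(11S)-cis,anti,cis,anti,cis-tetracyclo[6.4.0.0(2,7).0(3,6)]dodecan-11-yl]octyl}oxy)propane-1,3-diol, chain cis to ring B | OCC(CO)OCCCCCCCC[C@H]1CC[C@@H]2[C@H](C1)[C@H]1[C@@H]3CC[C@@H]3[C@@H]21 | target

Total step count: 13
Longest linear sequence: 12 steps (steps 1–8 and 10–13); step 9 is the convergent branch.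

Steps most likely to fail

Step 10. Enzymatic acyl transfer to the hindered bicyclic alcohol may be too slow, or may discriminate the enantiomers too weakly with the long-chain acid as acyl donor, so that the ester would form with insufficient enantiomeric purity. The fallback sets out from 13 and replaces the enzyme by a covalent resolution. Acylation of 13 with (S)-2-methoxy-2-phenylacetyl chloride (pyridine, DMAP, CH2Cl2) gives two diastereomers, the (9R)-alcohol (S)-2-methoxy-2-phenylacetate F1 and the (9S)-alcohol (S)-2-methoxy-2-phenylacetate F2, which are separated by chromatography or crystallisation. Methanolysis of F1 (K2CO3, MeOH) releases the (9R)-alcohol F3 as a single enantiomer, and carbodiimide esterification of F3 with 16 (EDC·HCl, DMAP, CH2Cl2) comes back to the route at 17.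

Step 11. The [3,3] shift has to pass through a transition state on the concave face of a ring flattened by the fused cyclobutane, and may be outrun by decomposition of the silyl ketene acetal (elimination, ketene loss, C-silylation). The fallback sets out from 17 and forms the same bond by copper-catalysed allylic substitution. Methanolysis (K2CO3, MeOH) gives the (9R)-alcohol F3, and a Mitsunobu reaction with pyridine-2-carboxylic acid (PPh3, DIAD, THF) inverts C9 to the (9S)-picolinate F4, whose oxygen now lies on the convex face. In parallel 14 is alkylated with 1,8-dibromooctane (NaH, DMF) to the bromo ether F5, which is converted (Mg, THF) into the Grignard reagent F6. CuBr·SMe2-catalysed anti-SN2' substitution of F4 by F6 (THF, −40 °C) places the chain on C11 on the face opposite to the leaving group, that is cis to ring B, and gives the alkene acetal F7. Hydrogenation of F7 (H2, Pd(OH)2/C) saturates the alkene and removes the acetal, so the route comes back at 22 without the decarboxylation.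

Step 13. Oxidation of the carboxylate may be inefficient in a substrate with two free hydroxyls, or the secondary radical may be oxidised further before hydrogen-atom transfer. The fallback sets out from 20 and moves the decarboxylation ahead of the hydrogenation. Coupling of 20 with N-hydroxyphthalimide (N,N'-diisopropylcarbodiimide, DMAP, CH2Cl2) gives the N-acyloxyphthalimide F8. Reductive radical decarboxylation of F8 ([Ru(bpy)3]Cl2 as photocatalyst, 1-benzyl-1,4-dihydronicotinamide, t-BuSH, visible light) gives the alkene acetal F7, and hydrogenation of F7 (H2, Pd(OH)2/C) comes back to the route at 22.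

Further compounds
F1 | step 10 | (9R)-cis,anti,cis,anti,cis-tetracyclo[6.4.0.0(2,7).0(3,6)]dodec-10-en-9-yl (S)-2-methoxy-2-phenylacetate | C1=C[C@@H](OC(=O)[C@@H](OC)c4ccccc4)[C@@H]2[C@H](C1)[C@H]1[C@@H]3CC[C@@H]3[C@@H]21
F2 | step 10 | (9S)-cis,anti,cis,anti,cis-tetracyclo[6.4.0.0(2,7).0(3,6)]dodec-10-en-9-yl (S)-2-methoxy-2-phenylacetate (diastereomer that is removed) | C1=C[C@H](OC(=O)[C@@H](OC)c4ccccc4)[C@H]2[C@@H](C1)[C@@H]1[C@H]3CC[C@H]3[C@H]21
F3 | step 10 | (9R)-cis,anti,cis,anti,cis-tetracyclo[6.4.0.0(2,7).0(3,6)]dodec-10-en-9-ol, single enantiomer of 13 | C1=C[C@@H](O)[C@@H]2[C@H](C1)[C@H]1[C@@H]3CC[C@@H]3[C@@H]21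
F4 | step 11 | (9S)-cis,anti,cis,anti,cis-tetracyclo[6.4.0.0(2,7).0(3,6)]dodec-10-en-9-yl pyridine-2-carboxylate, oxygen trans to ring B | C1=C[C@H](OC(=O)c4ccccn4)[C@@H]2[C@H](C1)[C@H]1[C@@H]3CC[C@@H]3[C@@H]21
F5 | step 11 | 5-[(8-bromooctyl)oxy]-cis-2-phenyl-1,3-dioxane | BrCCCCCCCCO[C@H]1CO[C@@H](c2ccccc2)OC1
F6 | step 11 | {8-[(cis-2-phenyl-1,3-dioxan-5-yl)oxy]octyl}magnesium bromide | Br[Mg]CCCCCCCCO[C@H]1CO[C@@H](c2ccccc2)OC1
F7 | step 11 | 5-({8-[cis,anti,cis,anti,cis-tetracyclo[6.4.0.0(2,7).0(3,6)]dodec-9-en-11-yl]octyl}oxy)-cis-2-phenyl-1,3-dioxane, chain cis to ring B | C(CCCCCCCO[C@H]4CO[C@@H](c5ccccc5)OC4)[C@H]1C=C[C@@H]2[C@H](C1)[C@H]1[C@@H]3CC[C@@H]3[C@@H]21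
F8 | step 13 | 1,3-dioxoisoindolin-2-yl ester of 20 | O=C(ON6C(=O)c7ccccc7C6=O)C(CCCCCCCO[C@H]4CO[C@@H](c5ccccc5)OC4)[C@H]1C=C[C@@H]2[C@H](C1)[C@H]1[C@@H]3CC[C@@H]3[C@@H]21
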